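**Plan**
- Cuts, in retrosynthetic order: (a) take off the 7-O-TIPS and 2'-O-Ts groups and put a helper carbonyl back at C4 (isoflavanone level); (b) C2–C3 of ring C; (c) C3–C1' between the ketone side chain and ring B; (d) the C3'–CH2 bond of the prenyl group.
- Enabling feature: ring A carries oxygen on both carbons next to C4a (C5–OMe and C8a–O1), and O1–C2H2 is at the oxidation level of a methyl ether. Opening C2–C3 therefore leaves a symmetric 2,6-dimethoxy-4-oxyphenyl group with two equivalent OCH3 groups. A carbene at C3 can insert into either one, and the untouched one becomes the 5-OMe.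
- Forward order: ring B is prenylated (O-alkylation, semihydrogenation, Claisen) and tosylated, then joined to the ring A acetophenone by ketone α-arylation. Diazo transfer follows, and ring C closes last by C–H insertion. The C4 carbonyl is then removed and both phenols are freed.
- Stereochemistry: C3 is the only stereocentre. It is created at the carbene carbon during ring closure under control of a chiral dirhodium tetracarboxylate, and it is handled without base until C4 is no longer a carbonyl.

Key step: step 8

Assumption: no reliable model gives the sense of induction in step 8, so the catalyst antipode written is provisional; both antipodes can be bought, and the one that gives 3R is used.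

Step 1
Reactants: 1 2-bromo-5-methoxyphenol; 2 3-chloro-3-methylbut-1-yne
Product: 3 1-bromo-4-methoxy-2-[(2-methylbut-3-yn-2-yl)oxy]benzene
Conditions: CuCl2·2H2O (0.5 mol %), DBU, MeCN, 0 °C
Reagents that add atoms: none
Why: Copper-catalysed O-alkylation of a phenoxide with a tertiary propargylic chloride is the standard entry to aryl 1,1-dimethylpropargyl ethers and leaves the aryl bromide untouched.

Step 2
Reactants: 3 1-bromo-4-methoxy-2-[(2-methylbut-3-yn-2-yl)oxy]benzene
Product: 4 1-bromo-4-methoxy-2-[(2-methylbut-3-en-2-yl)oxy]benzene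
Conditions: H2 (1 atm), Pd/CaCO3 poisoned with Pb(OAc)2, quinoline, EtOAc, rt
Reagents that add atoms: none
Why: Lindlar semihydrogenation stops at the terminal alkene, and the poisoned palladium should not hydrogenolyse the electron-rich C–Br bond.

Step 3
Reactants: 4 1-bromo-4-methoxy-2-[(2-methylbut-3-en-2-yl)oxy]benzene
Product: 6 6-bromo-3-methoxy-2-(3-methylbut-2-enyl)phenol, via ortho-dienone 5 (not isolated)
Conditions: N,N-diethylaniline, 130 °C
Reagents that add atoms: none
Why: In this aromatic Claisen rearrangement the only ortho carbon that bears hydrogen lies between the oxygen and the OMe group, and the [3,3] allyl inversion turns the 1,1-dimethylallyl ether into the linear prenyl group before tautomerisation to the phenol.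

Step 4
Reactants: 6 6-bromo-3-methoxy-2-(3-methylbut-2-enyl)phenol
Product: 7 6-bromo-3-methoxy-2-(3-methylbut-2-enyl)phenyl 4-methylbenzenesulfonate
Conditions: TsCl, Et3N, DMAP (cat.), CH2Cl2, 0 °C to rt
Reagents that add atoms: 4-methylbenzenesulfonyl chloride, Cc1ccc(cc1)S(=O)(=O)Cl
Why: Routine phenol sulfonylation; the tosyl group is chosen because it has no C–H bond next to the phenolic oxygen, does not migrate to a neighbouring enolate oxygen as a silyl group could, and keeps the phenol from trapping the prenyl group under acid.

Step 5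
Reactants: 8 1-(4-hydroxy-2,6-dimethoxyphenyl)ethanone
Product: 9 1-[2,6-dimethoxy-4-(triisopropylsilyloxy)phenyl]ethanone
Conditions: TIPSCl, imidazole, DMF, rt
Reagents that add atoms: chlorotriisopropylsilane, CC(C)[Si](Cl)(C(C)C)C(C)C
Why: Standard silylation of the unhindered para phenol; the silyloxy group stays an electron donor, which later helps ionisation at C4.

Step 6
Reactants: 7 6-bromo-3-methoxy-2-(3-methylbut-2-enyl)phenyl 4-methylbenzenesulfonate; 9 1-[2,6-dimethoxy-4-(triisopropylsilyloxy)phenyl]ethanone
Product: 10 1-[2,6-dimethoxy-4-(triisopropylsilyloxy)phenyl]-2-[4-methoxy-3-(3-methylbut-2-enyl)-2-(tosyloxy)phenyl]ethanone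
Conditions: Pd2(dba)3 (2 mol %), Xantphos (5 mol %), K3PO4, toluene, 90 °C
Reagents that add atoms: none
Why: Palladium-catalysed α-arylation of a methyl ketone (oxidative addition of zerovalent palladium into C–Br, enolate exchange, reductive elimination); Xantphos with the mild base K3PO4 favours monoarylation, does not activate the aryl sulfonate and spares the silyl ether.

Step 7
Reactants: 10 1-[2,6-dimethoxy-4-(triisopropylsilyloxy)phenyl]-2-[4-methoxy-3-(3-methylbut-2-enyl)-2-(tosyloxy)phenyl]ethanone
Product: 11 2-diazo-1-[2,6-dimethoxy-4-(triisopropylsilyloxy)phenyl]-2-[4-methoxy-3-(3-methylbut-2-enyl)-2-(tosyloxy)phenyl]ethanone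
Conditions: 4-acetamidobenzenesulfonyl azide, DBU, dry MeCN, 0 °C to rt
Reagents that add atoms: 4-acetamidobenzenesulfonyl azide, CC(=O)Nc1ccc(cc1)S(=O)(=O)N=[N+]=[N-]
Why: In this Regitz diazo transfer the benzylic methylene, doubly activated by the carbonyl and aryl groups, is acidic enough for DBU, as is usual for benzyl aryl ketones.

Step 8
Reactants: 11 2-diazo-1-[2,6-dimethoxy-4-(triisopropylsilyloxy)phenyl]-2-[4-methoxy-3-(3-methylbut-2-enyl)-2-(tosyloxy)phenyl]ethanone
Product: 13 (3R)-5-methoxy-3-[4-methoxy-3-(3-methylbut-2-enyl)-2-(tosyloxy)phenyl]-7-(triisopropylsilyloxy)chroman-4-one, via rhodium carbene 12 (not isolated)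
Conditions: Rh2(S-PTAD)4 (1 mol %), 4 Å molecular sieves, CH2Cl2, slow addition of 11, 0 °C to rt; short pad of neutral silica, used at once
Reagents that add atoms: none
Why: Proposed new method: the divalent-rhodium dimer expels N2 from 11 to give the donor/acceptor carbene 12, whose electrophilic C3 takes up a C–H bond of an ortho OCH3 group in a concerted, asynchronous three-centre insertion, with the ether oxygen stabilising the positive charge that builds up on the methyl carbon. The closest known reaction types are the dirhodium-catalysed 1,6 C–H insertion of o-alkoxyaryl diazoketones next to the ether oxygen, which gives chroman-4-ones, and the enantioselective intermolecular insertion of aryl-substituted donor/acceptor carbenes into the primary C–H bonds of methyl ethers; new here is the combination, an α-aryl-α-diazoketone inserting into an aryl O–CH3 group. Ring C closes by 1,6-insertion through the six-membered array C3–C4–C4a–C8a–O1–C2. C3, the only new stereocentre, is the carbene carbon itself, and its configuration is set by the face of the Rh=C unit that the chiral carboxylate pocket leaves open to the C–H bond. The step needs this insertion to beat all other carbene outlets, and the substrate secures that: a 1,2-hydride shift is impossible because C4 is a carbonyl, the normally preferred 1,5-insertion has no C–H to use because the 2'-oxygen carries a sulfonyl group, and the prenyl alkene sits meta to the carbene-bearing carbon and cannot reach it. The two OCH3 groups interchange by rotation about C4–C4a, so either one leads to 13, and attack of the methoxy oxygen to give a five-membered oxonium ylide should be reversible because methyl migrates poorly.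

Step 9
Reactants: 13 (3R)-5-methoxy-3-[4-methoxy-3-(3-methylbut-2-enyl)-2-(tosyloxy)phenyl]-7-(triisopropylsilyloxy)chroman-4-one
Product: 14 (3R)-5-methoxy-3-[4-methoxy-3-(3-methylbut-2-enyl)-2-(tosyloxy)phenyl]-7-(triisopropylsilyloxy)chroman-4-ol (mixture of C4 epimers)
Conditions: i-Bu2AlH, CH2Cl2, −78 °C; aq. potassium sodium tartrate work-up
Reagents that add atoms: none
Why: This 1,2-reduction uses a Lewis-acidic, non-basic hydride donor, so hydride should arrive before C3 can enolise; the new C4 centre forms without control, which does not matter because step 10 removes it.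

Step 10
Reactants: 14 (3R)-5-methoxy-3-[4-methoxy-3-(3-methylbut-2-enyl)-2-(tosyloxy)phenyl]-7-(triisopropylsilyloxy)chroman-4-ol
Product: 15 (3R)-5-methoxy-3-[4-methoxy-3-(3-methylbut-2-enyl)-2-(tosyloxy)phenyl]-7-(triisopropylsilyloxy)chroman
Conditions: Et3SiH (5 equiv), CF3CO2H (2 equiv), CH2Cl2, −40 °C
Reagents that add atoms: none
Why: This is an ionic hydrogenation of a benzylic alcohol: the three oxygen donors of ring A let C4–OH ionise under weak acid at low temperature, excess silane delivers hydride quickly, and the trisubstituted alkene, the tosylate and the C3 configuration should survive.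

Step 11
Reactants: 15 (3R)-5-methoxy-3-[4-methoxy-3-(3-methylbut-2-enyl)-2-(tosyloxy)phenyl]-7-(triisopropylsilyloxy)chroman
Product: 16 (3R)-3-[2-hydroxy-4-methoxy-3-(3-methylbut-2-enyl)phenyl]-5-methoxychroman-7-ol
Conditions: KOH, 1,4-dioxane–H2O, 80 °C, argon; then aq. NH4Cl
Reagents that add atoms: none
Why: Hydroxide attacks silicon of the aryl silyl ether and sulfur of the aryl sulfonate, so both phenols are freed in one operation; leaving out alcohol solvents avoids alkyl tosylates that could alkylate the phenoxides, and C3–H is not acidic, so the stereocentre holds.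

**Compound list**
1 | 2-bromo-5-methoxyphenol | COc1ccc(Br)c(O)c1 | starting material
2 | 3-chloro-3-methylbut-1-yne | CC(C)(Cl)C#C | starting material
3 | 1-bromo-4-methoxy-2-[(2-methylbut-3-yn-2-yl)oxy]benzene | COc1ccc(Br)c(OC(C)(C)C#C)c1 | intermediate
4 | 1-bromo-4-methoxy-2-[(2-methylbut-3-en-2-yl)oxy]benzene | COc1ccc(Br)c(OC(C)(C)C=C)c1 | intermediate
5 | 2-bromo-5-methoxy-6-(3-methylbut-2-enyl)cyclohexa-2,4-dien-1-one (racemic, not isolated) | COC1=CC=C(Br)C(=O)C1CC=C(C)C | intermediate
6 | 6-bromo-3-methoxy-2-(3-methylbut-2-enyl)phenol | COc1ccc(Br)c(O)c1CC=C(C)C | intermediate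
7 | 6-bromo-3-methoxy-2-(3-methylbut-2-enyl)phenyl 4-methylbenzenesulfonate | COc1ccc(Br)c(OS(=O)(=O)c2ccc(C)cc2)c1CC=C(C)C | intermediate
8 | 1-(4-hydroxy-2,6-dimethoxyphenyl)ethanone | COc1cc(O)cc(OC)c1C(C)=O | starting material
9 | 1-[2,6-dimethoxy-4-(triisopropylsilyloxy)phenyl]ethanone | COc1cc(O[Si](C(C)C)(C(C)C)C(C)C)cc(OC)c1C(C)=O | intermediate
10 | deoxybenzoin: 1-[2,6-dimethoxy-4-(triisopropylsilyloxy)phenyl]-2-[4-methoxy-3-(3-methylbut-2-enyl)-2-(tosyloxy)phenyl]ethanone | COc1cc(O[Si](C(C)C)(C(C)C)C(C)C)cc(OC)c1C(=O)Cc1ccc(OC)c(CC=C(C)C)c1OS(=O)(=O)c1ccc(C)cc1 | intermediate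
11 | 2-diazo derivative of 10 | COc1cc(O[Si](C(C)C)(C(C)C)C(C)C)cc(OC)c1C(=O)C(=[N+]=[N-])c1ccc(OC)c(CC=C(C)C)c1OS(=O)(=O)c1ccc(C)cc1 | intermediate
12 | rhodium carbene from 11 (not isolated; the SMILES shows only the carbene-bearing Rh atom of the Rh2L4 core) | COc1cc(O[Si](C(C)C)(C(C)C)C(C)C)cc(OC)c1C(=O)C(=[Rh])c1ccc(OC)c(CC=C(C)C)c1OS(=O)(=O)c1ccc(C)cc1 | intermediate
13 | (3R)-5-methoxy-3-[4-methoxy-3-(3-methylbut-2-enyl)-2-(tosyloxy)phenyl]-7-(triisopropylsilyloxy)chroman-4-one | COc1cc(O[Si](C(C)C)(C(C)C)C(C)C)cc2c1C(=O)[C@H](c1ccc(OC)c(CC=C(C)C)c1OS(=O)(=O)c1ccc(C)cc1)CO2 | intermediate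
14 | (3R)-chroman-4-ol from 13, mixture of C4 epimers | COc1cc(O[Si](C(C)C)(C(C)C)C(C)C)cc2c1C(O)[C@H](c1ccc(OC)c(CC=C(C)C)c1OS(=O)(=O)c1ccc(C)cc1)CO2 | intermediate
15 | (3R)-5-methoxy-3-[4-methoxy-3-(3-methylbut-2-enyl)-2-(tosyloxy)phenyl]-7-(triisopropylsilyloxy)chroman | COc1cc(O[Si](C(C)C)(C(C)C)C(C)C)cc2c1C[C@H](c1ccc(OC)c(CC=C(C)C)c1OS(=O)(=O)c1ccc(C)cc1)CO2 | intermediate
16 | (3R)-3-[2-hydroxy-4-methoxy-3-(3-methylbut-2-enyl)phenyl]-5-methoxychroman-7-ol | COc1cc(O)cc2c1C[C@H](c1ccc(OC)c(CC=C(C)C)c1O)CO2 | target

**Totals**
- Total steps: 11.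
- Longest linear sequence: 10 steps (1, 2, 3, 4, 6, 7, 8, 9, 10, 11).

**Steps most likely to fail**

Step 8.
- What may go wrong: the carbene may be drained off by attack of the methoxy oxygen followed by methyl migration, or by dimerisation. The insertion may also proceed with poor facial selectivity.
- Fallback (known chemistry only), setting out from 10: MgI2·OEt2 in toluene–Et2O, chelated to the ketone, removes one of the two equivalent ortho methyl groups and should give the 2-hydroxy-6-methoxy deoxybenzoin F1. Paraformaldehyde and Et2NH in refluxing EtOH (α-methylenation followed by oxa-Michael closure) then supply C2 and close ring C to the racemic isoflavanone F2.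
- F2 is the racemate of 13 and comes back to the route at the stage of 13. Because it is racemic, it is reduced by the dynamic kinetic resolution described under step 9 instead of by step 9 itself.

Step 9.
- What may go wrong: C3 may partly epimerise by enolisation before hydride delivery, or the hindered, electron-rich ketone may be reduced only sluggishly.
- Fallback, setting out from 13: asymmetric transfer hydrogenation with dynamic kinetic resolution, RuCl[(R,R)-TsDPEN](p-cymene) in HCO2H–Et3N at 40 °C. The amine deliberately equilibrates C3 while the catalyst reduces only one enantiomer of the ketone from one face, a known process for isoflavanones.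
- This should give the (3R,4R)-cis-isoflavan-4-ol F3. F3 is one C4 epimer of 14, takes its place in step 10 and comes back to the route at 15. The source of configuration thus changes from retention of an existing centre to catalyst control.

Step 10.
- What may go wrong: the ionised C4 may lose the C3 hydrogen by elimination or hydride shift, which erases the stereocentre. The acid may also attack the prenyl double bond.
- Fallback, setting out from 14: radical instead of cationic deoxygenation (Barton–McCombie). PhOC(S)Cl, pyridine and DMAP in CH2Cl2 should give the C4 O-phenyl thionocarbonate F4. Bu3SnH and AIBN in toluene at 80 °C then replace the C–O bond by C–H through a benzylic radical that touches neither C3 nor the remote alkene, coming back to the route at 15.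

**Further compounds**
F1 | step 8 | 1-[2-hydroxy-6-methoxy-4-(triisopropylsilyloxy)phenyl]-2-[4-methoxy-3-(3-methylbut-2-enyl)-2-(tosyloxy)phenyl]ethanone | COc1cc(O[Si](C(C)C)(C(C)C)C(C)C)cc(O)c1C(=O)Cc1ccc(OC)c(CC=C(C)C)c1OS(=O)(=O)c1ccc(C)cc1
F2 | step 8 | racemic 5-methoxy-3-[4-methoxy-3-(3-methylbut-2-enyl)-2-(tosyloxy)phenyl]-7-(triisopropylsilyloxy)chroman-4-one | COc1cc(O[Si](C(C)C)(C(C)C)C(C)C)cc2c1C(=O)C(c1ccc(OC)c(CC=C(C)C)c1OS(=O)(=O)c1ccc(C)cc1)CO2
F3 | step 9 | (3R,4R)-cis-5-methoxy-3-[4-methoxy-3-(3-methylbut-2-enyl)-2-(tosyloxy)phenyl]-7-(triisopropylsilyloxy)chroman-4-ol | COc1cc(O[Si](C(C)C)(C(C)C)C(C)C)cc2c1[C@H](O)[C@H](c1ccc(OC)c(CC=C(C)C)c1OS(=O)(=O)c1ccc(C)cc1)CO2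
F4 | step 10 | O-phenyl thionocarbonate of 14 at C4 | COc1cc(O[Si](C(C)C)(C(C)C)C(C)C)cc2c1C(OC(=S)Oc1ccccc1)[C@H](c1ccc(OC)c(CC=C(C)C)c1OS(=O)(=O)c1ccc(C)cc1)CO2
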